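All runs are calculated on assumed constants; noise was put on by code.

Q is what one branch of a fork leaves behind: in the earlier runs Q and J together fall short of the charge, so a molecule of J either passes through Z to Q or enters a missing pool.

| flask | J | Z | remark | time |
|---|---|---|---|---|
| north-east | 0.022 M | 0.17 mM | run made earlier |  |
| south | 0.040 M | 0.17 mM | run made earlier |  |
| south-west | 0.062 M | 0.17 mM | run made earlier |  |
| north | 0.020 M | 0.19 mM | run made earlier |  |
| red | 0.020 M | 0.17 mM |  | 3.0 h |
| ochre | 0.080 M | 0.12 mM |  | 5.0 h |

- north-east (time / h: Q / %, J / %): 0.833: 38.1, 50.2; 1.50: 55.1, 28.5; 2.50: 67.9, 11.6; 3.00: 71.7, 8.4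
- south (time / h: Q / %, J / %): 0.250: 11.9, 83.9; 0.500: 22.2, 68.7; 1.33: 46.6, 36.5; 3.00: 69.1, 8.5
- south-west (time / h: Q / %, J / %): 0.417: 16.2, 76.0; 1.00: 35.2, 49.2; 2.00: 55.6, 22.8; 3.00: 66.6, 11.8
- north (time / h: Q / %, J / %): 0.250: 15.6, 80.1; 0.500: 28.7, 62.9; 1.33: 54.5, 28.7; 3.00: 75.3, 6.9

(standard deviation of a reading: 0.5 percentage points)



- the flask that ends with the higher amount of Q, in percent of the J charged, or "neither" when 2 percentage points or less lies between them (red / ochre / neither)
- final Q, as a percentage of the J charged, in red
- final Q, as a percentage of the J charged, in ochre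

The ladder starts with capacity. In north-east, Z is 0.773 % of the J charged, far less than the 19.9 % missing at 3.00 h, so at one J per Z the pool does not sit on the catalyst. Next comes the catalytic exit. Taking both exits as pseudo-first-order over the whole run, the last south-west reading gives a total constant of 0.712 h⁻¹, and Q per J consumed is 75.5 %. South-west's catalytic constant is therefore 0.538 h⁻¹, a half-life of 1.29 h. The leak to the pool is slower at 0.174 h⁻¹, a half-life of 3.98 h. North reads 0.170 h⁻¹ for the leak, so the leak barely moves with Z or J. The catalytic constants of north, 0.721 h⁻¹, and north-east, 0.646 h⁻¹, stand in the ratio 1.12, and their Z in the ratio 1.12. The last rung is a possible return from the pool: in north-east the pool reads 20.5 % at 2.50 h and 19.9 % at 3.00 h, whereas a one-way leak at 0.174 h⁻¹ on the J then present should add 0.87 percentage points. These readings hint at a return, and the leak constant, read as a net figure, carries it along.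

Scaling to ochre's Z gives a catalytic constant of 0.380 h⁻¹ beside the same leak, so ochre's fork share, the selectivity held through the run, is 68.5 %. After 5.0 h, ochre keeps 6.26 % of its J and makes 64.2 % of Q. This is a high-side figure, since the catalytic constant falls from north-east to south-west and ochre charges still more J. Red nearly repeats north-east, so its Q is put at 71.7 %, and red leads by 7.5 points. The forecast also chooses red, with 72.5 % and 66 %, both a little above these figures, on the ground that “Higher J/Z therefore wastes more J”.

The flasks give 71.7 % in red and 63.6 % in ochre, so red ends higher.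

    J ⇌ G (K = 3.00, k = 0.210 h⁻¹)
    E → Z + Q (k = 410 h⁻¹)
    J + Z ⇌ E (K = 17.0 L mol⁻¹, k = 11000 L mol⁻¹ h⁻¹)

Ochre's Q per J consumed comes to 68.7 %, against the fork share of 68.5 %, and its missing pool is G at 29.0 %. A neighbour of ochre has 3.0 × 10⁻⁵ M of Z, a quarter of ochre's charge. The same reckoning gives it a catalytic constant of 0.0949 h⁻¹ beside the leak of 0.174 h⁻¹, and a fork share of 35.2 %. That leaves 26.0 % of J and yields 26.1 % of Q. The neighbour flask ends with 29.0 % of J and 23.6 % of Q.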